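**Retrosynthetic overview**
1. Target 38 comes from CAN oxidation of its 1,4-dimethoxynaphthalene 37; the open-chain methyl centres C3', C7' and C11' come from one Ir-catalysed asymmetric hydrogenation of the all-E C2'/C6'/C10' triene 36.
2. C12'–C13' is made by alkylating the tosylhydrazone dianion of cyclopentyl methyl ketone 22 (C13' nucleophile; the C14' oxygen then leaves by hydrazone reduction) with allylic bromide 32, built from menadione and (2E,6E)-farnesyl bromide by ω-oxidation.
3. Ketone 22 comes from 1-acetyl-4-isopropenylcyclopentene 6: the isopropenyl group becomes the C19' ketone, an E-enoate, then C19' by CuH reduction and the tail by Wittig reaction; the acetyl group becomes an (S)-carbinol (CBS) that directs hydrogenation of C15'=C16' to the cis-1,3 ring.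
4. Structural basis: C13'–C20', the ring CH2 C15a and the C19' methyl are a ring-contracted p-menthane with C18' as its stereocentre, so 6 comes from aldol closure C15'–C16' of keto-aldehyde 4, itself from ring-olefin cleavage of (R)-limonene 1.
5. Ring order: the cyclopentane C15'–C16'–C17'–C18'–C15a is the only ring formed (step 3); the naphthalene ring system is bought as menadione.

Key step: step 3

Assumption: locants C1'–C23' number the side chain from the quinone and C15a is the ring CH2 between C15' and C18'; the hand of the chiral ligands in steps 9 and 22 is defined by the olefin face to be hydrogenated and would be confirmed on first use.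

**Route**

Step 1
Reactants: 1 (R)-limonene
Product: 2 (4R)-1-methyl-4-(prop-1-en-2-yl)-7-oxabicyclo[4.1.0]heptane (cis/trans epoxide mixture)
Conditions: mCPBA (1.0 equiv), NaHCO3, CH2Cl2, 0 °C
Reagents that add atoms: mCPBA, OOC(=O)c1cccc(Cl)c1
Why: Prilezhaev epoxidation is expected to take the more electron-rich trisubstituted ring olefin and spare the 1,1-disubstituted isopropenyl group, and since both epoxide diastereomers converge in step 2 and C4 is untouched no stereochemical issue arises.

Step 2
Reactants: 2 (4R)-limonene 1,2-oxide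
Product: 4 (3R)-6-oxo-3-(prop-1-en-2-yl)heptanal, via limonene-1,2-diol 3 (not isolated)
Conditions: H5IO6 (1.1 equiv), THF/H2O, 0 °C to rt
Reagents that add atoms: water, O
Why: Periodic acid first hydrolyses the epoxide to the 1,2-diol and then cleaves it (Malaprade glycol cleavage) in the same flask, and the stereocentre (future C18') is not enolisable in the keto-aldehyde and is retained.

Step 3
Reactants: 4 (3R)-6-oxo-3-(prop-1-en-2-yl)heptanal
Product: 6 1-[(4S)-4-(prop-1-en-2-yl)cyclopent-1-en-1-yl]ethan-1-one, via aldol adduct 5 (not isolated)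
Conditions: KOH (2% aq.), THF, rt, N2
Reagents that add atoms: none
Why: Hydroxide reversibly enolises the methyl ketone toward its ring-side methylene (C15'), this enolate adds to the aldehyde carbon C16' (bond C15'–C16'), and E1cB loss of water then gives the conjugated acetyl enone and drains all reversible aldol equilibria into one product. The closest known reaction type is the base-mediated aldol condensation of 1,6-keto-aldehydes to 1-acylcyclopentenes, which is established for this limonene-derived substrate. The cyclopentane C15'–C16'–C17'–C18'–C15a closes in the 5-(enolexo)-exo-trig mode. No stereocentre is created: C18' is β to the aldehyde and γ to the ketone, carries no acidic hydrogen and is carried through unchanged, while C15' and C16' end as sp2 carbons. The step needs chemoselectivity among three aldol modes, and hydroxide secures it because the unhindered aldehyde is the better acceptor and the ketone the donor, whereas the aldehyde-donor closure (to the cyclopentenecarbaldehyde) and the C13' methyl enolate (seven-membered ring) do not lead to this conjugated sink; secondary amines, which would activate the aldehyde as its enamine, are kept out.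

Step 4
Reactants: 6 1-[(4S)-4-(prop-1-en-2-yl)cyclopent-1-en-1-yl]ethan-1-one
Product: 8 1,1'-[(4S)-cyclopent-1-ene-1,4-diyl]di(ethan-1-one), via secondary ozonide 7 (not isolated)
Conditions: O3, CH2Cl2, −78 °C (Sudan Red 7B end-point); then Me2S, −78 °C to rt
Reagents that add atoms: ozone, [O-][O+]=O
Why: Criegee ozonolysis is expected to be chemoselective for the isolated 1,1-disubstituted olefin because the electron-poor enone olefin reacts far more slowly with ozone (the selectivity known for carvone), and the neutral reductive work-up leaves the now ketone-adjacent C18' untouched.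

Step 5
Reactants: 8 1,1'-[(4S)-cyclopent-1-ene-1,4-diyl]di(ethan-1-one)
Product: 9 1-[(4S)-4-(2-methyl-1,3-dioxolan-2-yl)cyclopent-1-en-1-yl]ethan-1-one
Conditions: TMSOCH2CH2OTMS (1.1 equiv), TMSOTf (2 mol%), CH2Cl2, −78 °C; pyridine quench
Reagents that add atoms: 1,2-bis(trimethylsilyloxy)ethane, C[Si](C)(C)OCCO[Si](C)(C)C
Why: Silyl-triflate-catalysed ketalisation with the bis-silylated glycol (Noyori conditions) discriminates the saturated C19' ketone from the less electrophilic conjugated C14' ketone, and at −78 °C under non-enolising conditions C18', here the only stereocentre, is not at risk.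

Step 6
Reactants: 9 1-[(4S)-4-(2-methyl-1,3-dioxolan-2-yl)cyclopent-1-en-1-yl]ethan-1-one
Product: 10 (1S)-1-[(4S)-4-(2-methyl-1,3-dioxolan-2-yl)cyclopent-1-en-1-yl]ethan-1-ol
Conditions: (R)-2-methyl-CBS-oxazaborolidine (15 mol%), catecholborane (1.5 equiv), toluene, −78 °C; MeOH, then aq. NaOH
Reagents that add atoms: none
Why: Corey–Bakshi–Shibata reduction treats the cyclopentenyl group as the large and methyl as the small substituent, so the (R)-catalyst should give the (S)-carbinol at C14' under reagent control (C18' is remote), with catecholborane at low temperature avoiding hydroboration of the olefin.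

Step 7
Reactants: 10 (1S)-1-[(4S)-4-(2-methyl-1,3-dioxolan-2-yl)cyclopent-1-en-1-yl]ethan-1-ol
Product: 11 1-[(1S)-3-[(1S)-1-hydroxyethyl]cyclopent-3-en-1-yl]ethan-1-one
Conditions: PPTS (10 mol%), acetone/H2O (10:1), 40 °C
Reagents that add atoms: water, O
Why: Mild acid-catalysed ketal hydrolysis frees the C19' methyl ketone, PPTS being too weak to ionise the secondary allylic alcohol or to enolise the ketone toward C18'.

Step 8
Reactants: 11 1-[(1S)-3-[(1S)-1-hydroxyethyl]cyclopent-3-en-1-yl]ethan-1-one; 12 triethyl phosphonoacetate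
Product: 14 ethyl (2E)-3-[(1S)-3-[(1S)-1-hydroxyethyl]cyclopent-3-en-1-yl]but-2-enoate, via phosphonate carbanion 13 (not isolated)
Conditions: NaH (2.3 equiv), 12 (1.3 equiv), THF, 0 °C; then 11, rt to 45 °C
Reagents that add atoms: none
Why: Horner–Wadsworth–Emmons olefination of the methyl ketone should give mainly the E-enoate (cyclopentyl trans to the ester; the minor Z isomer is removed by chromatography), and the stabilised phosphonate anion is too weak a base to enolise the ketone quickly toward C18'.

Step 9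
Reactants: 14 ethyl (2E)-3-[(1S)-3-[(1S)-1-hydroxyethyl]cyclopent-3-en-1-yl]but-2-enoate
Product: 16 ethyl (3R)-3-[(1S)-3-[(1S)-1-hydroxyethyl]cyclopent-3-en-1-yl]butanoate, via O-silyl ester 15 (not isolated)
Conditions: Cu(OAc)2·H2O (3 mol%), DTBM-SEGPHOS (3 mol%, antipode that delivers H to the Re face of C19'), (EtO)2MeSiH (3 equiv), t-BuOH (1.2 equiv), toluene, 0 °C to rt; then K2CO3 (cat.), MeOH, rt
Reagents that add atoms: none
Why: Copper hydride-catalysed asymmetric conjugate reduction of the E-β,β-disubstituted enoate sets C19' as R by ligand-controlled hydride delivery to its Re face, does not touch the isolated ring olefin, and the hydroxyl group, silylated in the flask, is freed by methanolysis.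

Step 10
Reactants: 16 ethyl (3R)-3-[(1S)-3-[(1S)-1-hydroxyethyl]cyclopent-3-en-1-yl]butanoate
Product: 17 (3R)-3-[(1S)-3-[(1S)-1-hydroxyethyl]cyclopent-3-en-1-yl]butanal
Conditions: DIBAL-H (2.2 equiv), CH2Cl2, −78 °C; MeOH, then aq. Rochelle salt
Reagents that add atoms: none
Why: DIBAL-H half-reduction at −78 °C stops at the aldehyde through the stable tetrahedral aluminate (one equivalent is consumed by the hydroxyl group), and C19' is β to the carbonyl and cannot epimerise.

Step 11
Reactants: 17 (3R)-3-[(1S)-3-[(1S)-1-hydroxyethyl]cyclopent-3-en-1-yl]butanal; 18 isobutyltriphenylphosphonium bromide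
Product: 20 (1S)-1-[(4S)-4-[(2R,4Z)-6-methylhept-4-en-2-yl]cyclopent-1-en-1-yl]ethan-1-ol, via isobutylidene ylide 19 (not isolated)
Conditions: 18 (2.5 equiv), KHMDS (2.4 equiv), THF, −78 to 0 °C; then 17
Reagents that add atoms: none
Why: Wittig olefination with the non-stabilised isobutylidene ylide (excess, the first equivalent deprotonating the alcohol) attaches C22', C23' and the two terminal methyls, and its Z/E ratio is irrelevant because the olefin is hydrogenated in step 12.

Step 12
Reactants: 20 (1S)-1-[(4S)-4-[(2R,4Z)-6-methylhept-4-en-2-yl]cyclopent-1-en-1-yl]ethan-1-ol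
Product: 21 (1S)-1-[(1R,3S)-3-[(2R)-6-methylheptan-2-yl]cyclopentyl]ethan-1-ol
Conditions: [Rh(nbd)(dppb)]BF4 (5 mol%), H2 (50 bar), CH2Cl2, rt
Reagents that add atoms: none
Why: In this hydroxyl-directed hydrogenation the cationic Rh binds the C14' hydroxyl and delivers H2 to the ring-olefin face on which the OH can sit while the carbinol H, not CH3, lies next to ring CH2 C15a (A(1,2) strain), which for the (S)-carbinol is the face opposite the C18' side chain, so C15' is formed with the C14' arm cis to the C18' substituent (directing and steric effects matched); the tail olefin is saturated in the same operation and the high pressure suppresses allylic alcohol isomerisation.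

Step 13
Reactants: 21 (1S)-1-[(1R,3S)-3-[(2R)-6-methylheptan-2-yl]cyclopentyl]ethan-1-ol
Product: 22 1-[(1R,3S)-3-[(2R)-6-methylheptan-2-yl]cyclopentyl]ethan-1-one
Conditions: Dess–Martin periodinane (1.3 equiv), NaHCO3, CH2Cl2, 0 °C to rt
Reagents that add atoms: none
Why: Dess–Martin oxidation under buffered, non-enolising conditions regenerates the methyl ketone without epimerising the adjacent C15' stereocentre.

Step 14
Reactants: 22 1-[(1R,3S)-3-[(2R)-6-methylheptan-2-yl]cyclopentyl]ethan-1-one
Product: 23 (E)-tosylhydrazone of 22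
Conditions: TsNHNH2 (1.05 equiv), THF, 4 Å MS, rt
Reagents that add atoms: p-toluenesulfonyl hydrazide, Cc1ccc(cc1)S(=O)(=O)NN
Why: Condensation under neutral conditions should give mainly the E-tosylhydrazone (sulfonamide nitrogen syn to the methyl group), which prepares regioselective deprotonation at C13' and removes the enolisable carbonyl next to C15'.

Step 15
Reactants: 24 menadione
Product: 26 1,4-dimethoxy-2-methylnaphthalene, via menadiol 25 (not isolated)
Conditions: Na2S2O4, Bu4NBr (cat.), THF/H2O, rt; then aq. KOH, Me2SO4, rt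
Reagents that add atoms: dimethyl sulfate, COS(=O)(=O)OC
Why: Dithionite reduction to the hydroquinone followed by Williamson O-methylation (reductive methylation) masks the quinone as the bis-methyl ether that CAN reopens at the end.

Step 16
Reactants: 26 1,4-dimethoxy-2-methylnaphthalene
Product: 27 2-bromo-1,4-dimethoxy-3-methylnaphthalene
Conditions: Br2 (1.05 equiv), CH2Cl2, 0 °C, dark
Reagents that add atoms: bromine, BrBr
Why: Electrophilic aromatic bromination takes the only free position of the electron-rich dimethoxy-substituted ring.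

Step 17
Reactants: 27 2-bromo-1,4-dimethoxy-3-methylnaphthalene; 28 (2E,6E)-farnesyl bromide
Product: 30 1,4-dimethoxy-2-methyl-3-[(2E,6E)-3,7,11-trimethyldodeca-2,6,10-trien-1-yl]naphthalene, via aryllithium 29 (not isolated)
Conditions: n-BuLi (1.05 equiv), THF, −78 °C; then CuBr·SMe2 (10 mol%), 28, −78 to 0 °C
Reagents that add atoms: none
Why: Bromine–lithium exchange and copper-catalysed SN2 coupling of the aryl metal with the primary allylic bromide attach the farnesyl chain through C1' with retention of the E olefin geometries.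

Step 18
Reactants: 30 1,4-dimethoxy-2-methyl-3-[(2E,6E)-3,7,11-trimethyldodeca-2,6,10-trien-1-yl]naphthalene
Product: 31 (2E,6E,10E)-12-(1,4-dimethoxy-3-methylnaphthalen-2-yl)-2,6,10-trimethyldodeca-2,6,10-trien-1-ol
Conditions: SeO2 (0.3 equiv), t-BuOOH (3 equiv), salicylic acid (0.1 equiv), CH2Cl2, 0 °C to rt, stopped at partial conversion; NaBH4, MeOH, 0 °C to return any enal to 31
Reagents that add atoms: selenium dioxide, O=[Se]=O; tert-butyl hydroperoxide, CC(C)(C)OO
Why: Selenium dioxide allylic oxidation (ene reaction, then [2,3]-sigmatropic shift) is selective for the E-methyl group of the terminal, most accessible trisubstituted olefin and gives the E allylic alcohol whose carbinol carbon is the future C12'.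

Step 19
Reactants: 31 (2E,6E,10E)-12-(1,4-dimethoxy-3-methylnaphthalen-2-yl)-2,6,10-trimethyldodeca-2,6,10-trien-1-ol
Product: 32 2-[(2E,6E,10E)-12-bromo-3,7,11-trimethyldodeca-2,6,10-trien-1-yl]-1,4-dimethoxy-3-methylnaphthalene
Conditions: CBr4 (1.3 equiv), PPh3 (1.3 equiv), CH2Cl2, 0 °C
Reagents that add atoms: carbon tetrabromide, BrC(Br)(Br)Br
Why: The Appel reaction converts the primary allylic alcohol into the bromide under neutral conditions without allylic transposition or loss of E geometry.

Step 20
Reactants: 23 (E)-tosylhydrazone of 22; 32 allylic bromide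
Product: 34 C13'-alkylated tosylhydrazone, via tosylhydrazone dianion 33 (not isolated)
Conditions: n-BuLi (2.05 equiv), THF, −78 to −50 °C; then 32 (1.2 equiv), −78 to −40 °C; aq. NH4Cl at −40 °C
Reagents that add atoms: none
Why: Double deprotonation of the E-tosylhydrazone (N–H, then the syn methyl group C13'; Shapiro-type dianion) gives a carbon nucleophile that the allylic bromide alkylates at C13' in an SN2 reaction, forming C12'–C13' without touching C15' or the E olefins, the monoanion being quenched cold before it can eliminate.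

Step 21
Reactants: 34 C13'-alkylated tosylhydrazone
Product: 36 1,4-dimethoxy-2-methyl-3-[(2E,6E,10E)-3,7,11-trimethyl-14-[(1R,3S)-3-[(2R)-6-methylheptan-2-yl]cyclopentyl]tetradeca-2,6,10-trien-1-yl]naphthalene, via N-boryl tosylhydrazine 35 (not isolated)
Conditions: catecholborane (1.5 equiv), CHCl3, 0 °C to rt; then NaOAc·3H2O (3 equiv), reflux
Reagents that add atoms: none
Why: Catecholborane adds across the C=N bond and acetate-induced loss of sulfinate and dinitrogen (catecholborane variant of the Caglioti tosylhydrazone reduction) turns C14' into CH2 under conditions that neither hydroborate the trisubstituted olefins nor epimerise C15'.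

Step 22
Reactants: 36 triene
Product: 37 1,4-dimethoxy-2-methyl-3-[(3S,7S,11R)-3,7,11-trimethyl-14-[(1R,3S)-3-[(2R)-6-methylheptan-2-yl]cyclopentyl]tetradecyl]naphthalene
Conditions: [Ir(cod)(P,N)]BArF (P,N = chiral pyridyl phosphinite, antipode of the one that gives the natural R,R chain from E,E-tocotrienyl acetate; 3 mol%), H2 (50 bar), CH2Cl2, rt
Reagents that add atoms: none
Why: Iridium-catalysed asymmetric hydrogenation of unfunctionalised E-trisubstituted olefins (as established for tocotrienyl acetates) should deliver hydrogen under catalyst control to the same topological face of the three like-configured chain olefins, setting C3', C7' and C11' in one spatial sense (CIP 3'S,7'S,11'R) without affecting the existing centres.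

Step 23
Reactants: 37 saturated dimethoxynaphthalene
Product: 38 2-methyl-3-[(3S,7S,11R)-3,7,11-trimethyl-14-[(1R,3S)-3-[(2R)-6-methylheptan-2-yl]cyclopentyl]tetradecyl]naphthalene-1,4-dione (CNP0182328.1)
Conditions: CAN (2.5 equiv), MeCN/H2O (3:1), 0 °C
Reagents that add atoms: water, O
Why: Ceric ammonium nitrate oxidative demethylation of the 1,4-dimethoxyarene gives the 1,4-naphthoquinone, the quinone oxygens coming from water, while the saturated side chain is inert.

**Compound list**
1 | (R)-limonene | CC1=CC[C@@H](CC1)C(C)=C | starting material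
2 | (4R)-1-methyl-4-(prop-1-en-2-yl)-7-oxabicyclo[4.1.0]heptane (epoxide diastereomer mixture) | CC12OC1C[C@@H](CC2)C(C)=C | intermediate
3 | (4R)-1-methyl-4-(prop-1-en-2-yl)cyclohexane-1,2-diol (C1, C2 unspecified) | CC1(O)C(O)C[C@@H](CC1)C(C)=C | intermediate (not isolated)
4 | (3R)-6-oxo-3-(prop-1-en-2-yl)heptanal | O=CC[C@H](C(C)=C)CCC(C)=O | intermediate
5 | 1-[(4R)-2-hydroxy-4-(prop-1-en-2-yl)cyclopentyl]ethan-1-one (C1, C2 unspecified) | CC(=O)C1C(O)C[C@H](C(C)=C)C1 | intermediate (not isolated)
6 | 1-[(4S)-4-(prop-1-en-2-yl)cyclopent-1-en-1-yl]ethan-1-one | CC(=O)C1=CC[C@H](C(C)=C)C1 | intermediate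
7 | 1-[(4S)-4-(3-methyl-1,2,4-trioxolan-3-yl)cyclopent-1-en-1-yl]ethan-1-one (ozonide carbon unspecified) | CC(=O)C1=CC[C@H](C2(C)OCOO2)C1 | intermediate (not isolated)
8 | 1,1'-[(4S)-cyclopent-1-ene-1,4-diyl]di(ethan-1-one) | CC(=O)C1=CC[C@H](C(C)=O)C1 | intermediate
9 | 1-[(4S)-4-(2-methyl-1,3-dioxolan-2-yl)cyclopent-1-en-1-yl]ethan-1-one | CC(=O)C1=CC[C@H](C2(C)OCCO2)C1 | intermediate
10 | (1S)-1-[(4S)-4-(2-methyl-1,3-dioxolan-2-yl)cyclopent-1-en-1-yl]ethan-1-ol | C[C@H](O)C1=CC[C@H](C2(C)OCCO2)C1 | intermediate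
11 | 1-[(1S)-3-[(1S)-1-hydroxyethyl]cyclopent-3-en-1-yl]ethan-1-one | C[C@H](O)C1=CC[C@H](C(C)=O)C1 | intermediate
12 | triethyl phosphonoacetate | CCOC(=O)CP(=O)(OCC)OCC | starting material
13 | sodium (diethoxyphosphoryl)(ethoxycarbonyl)methanide | [Na+].CCOC(=O)[CH-]P(=O)(OCC)OCC | intermediate (not isolated)
14 | ethyl (2E)-3-[(1S)-3-[(1S)-1-hydroxyethyl]cyclopent-3-en-1-yl]but-2-enoate | CCOC(=O)/C=C(\C)[C@H]1CC=C([C@H](C)O)C1 | intermediate
15 | ethyl (3R)-3-[(1S)-3-[(1S)-1-[diethoxy(methyl)silyloxy]ethyl]cyclopent-3-en-1-yl]butanoate | CCOC(=O)C[C@@H](C)[C@H]1CC=C([C@H](C)O[Si](C)(OCC)OCC)C1 | intermediate (not isolated)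
16 | ethyl (3R)-3-[(1S)-3-[(1S)-1-hydroxyethyl]cyclopent-3-en-1-yl]butanoate | CCOC(=O)C[C@@H](C)[C@H]1CC=C([C@H](C)O)C1 | intermediate
17 | (3R)-3-[(1S)-3-[(1S)-1-hydroxyethyl]cyclopent-3-en-1-yl]butanal | O=CC[C@@H](C)[C@H]1CC=C([C@H](C)O)C1 | intermediate
18 | isobutyltriphenylphosphonium bromide | CC(C)C[P+](c1ccccc1)(c1ccccc1)c1ccccc1.[Br-] | starting material
19 | (2-methylpropylidene)triphenylphosphorane | CC(C)C=P(c1ccccc1)(c1ccccc1)c1ccccc1 | intermediate (not isolated)
20 | (1S)-1-[(4S)-4-[(2R,4Z)-6-methylhept-4-en-2-yl]cyclopent-1-en-1-yl]ethan-1-ol | CC(C)/C=C\C[C@@H](C)[C@H]1CC=C([C@H](C)O)C1 | intermediate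
21 | (1S)-1-[(1R,3S)-3-[(2R)-6-methylheptan-2-yl]cyclopentyl]ethan-1-ol | C[C@H](O)[C@@H]1CC[C@H]([C@H](C)CCCC(C)C)C1 | intermediate
22 | 1-[(1R,3S)-3-[(2R)-6-methylheptan-2-yl]cyclopentyl]ethan-1-one | CC(=O)[C@@H]1CC[C@H]([C@H](C)CCCC(C)C)C1 | intermediate
23 | 4-methyl-N'-[(1E)-1-[(1R,3S)-3-[(2R)-6-methylheptan-2-yl]cyclopentyl]ethylidene]benzenesulfonohydrazide | C/C(=N\NS(=O)(=O)c1ccc(C)cc1)[C@@H]1CC[C@H]([C@H](C)CCCC(C)C)C1 | intermediate
24 | menadione | CC1=CC(=O)c2ccccc2C1=O | starting material
25 | menadiol (2-methylnaphthalene-1,4-diol) | Cc1cc(O)c2ccccc2c1O | intermediate (not isolated)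
26 | 1,4-dimethoxy-2-methylnaphthalene | COc1cc(C)c(OC)c2ccccc12 | intermediate
27 | 2-bromo-1,4-dimethoxy-3-methylnaphthalene | COc1c(Br)c(C)c(OC)c2ccccc12 | intermediate
28 | (2E,6E)-farnesyl bromide | BrC/C=C(\C)CC/C=C(\C)CCC=C(C)C | starting material
29 | (1,4-dimethoxy-3-methylnaphthalen-2-yl)lithium | COc1c([Li])c(C)c(OC)c2ccccc12 | intermediate (not isolated)
30 | 1,4-dimethoxy-2-methyl-3-[(2E,6E)-3,7,11-trimethyldodeca-2,6,10-trien-1-yl]naphthalene | COc1c(C)c(C/C=C(\C)CC/C=C(\C)CCC=C(C)C)c(OC)c2ccccc12 | intermediate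
31 | (2E,6E,10E)-12-(1,4-dimethoxy-3-methylnaphthalen-2-yl)-2,6,10-trimethyldodeca-2,6,10-trien-1-ol | COc1c(C)c(C/C=C(\C)CC/C=C(\C)CC/C=C(\C)CO)c(OC)c2ccccc12 | intermediate
32 | 2-[(2E,6E,10E)-12-bromo-3,7,11-trimethyldodeca-2,6,10-trien-1-yl]-1,4-dimethoxy-3-methylnaphthalene | COc1c(C)c(C/C=C(\C)CC/C=C(\C)CC/C=C(\C)CBr)c(OC)c2ccccc12 | intermediate
33 | C13',N-dilithio dianion of tosylhydrazone 23 | [Li]C/C(=N\N([Li])S(=O)(=O)c1ccc(C)cc1)[C@@H]1CC[C@H]([C@H](C)CCCC(C)C)C1 | intermediate (not isolated)
34 | N'-[(4E,8E,12E)-14-(1,4-dimethoxy-3-methylnaphthalen-2-yl)-4,8,12-trimethyl-1-[(1R,3S)-3-[(2R)-6-methylheptan-2-yl]cyclopentyl]tetradeca-4,8,12-trien-1-ylidene]-4-methylbenzenesulfonohydrazide | COc1c(C)c(C/C=C(\C)CC/C=C(\C)CC/C=C(\C)CC/C(=N\NS(=O)(=O)c3ccc(C)cc3)[C@@H]3CC[C@H]([C@H](C)CCCC(C)C)C3)c(OC)c2ccccc12 | intermediate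
35 | N-(1,3,2-benzodioxaborol-2-yl)-N'-tosylhydrazine adduct of 34 (C14' sp3, unspecified) | COc1c(C)c(C/C=C(\C)CC/C=C(\C)CC/C=C(\C)CCC(N(NS(=O)(=O)c3ccc(C)cc3)B3Oc4ccccc4O3)[C@@H]3CC[C@H]([C@H](C)CCCC(C)C)C3)c(OC)c2ccccc12 | intermediate (not isolated)
36 | 1,4-dimethoxy-2-methyl-3-[(2E,6E,10E)-3,7,11-trimethyl-14-[(1R,3S)-3-[(2R)-6-methylheptan-2-yl]cyclopentyl]tetradeca-2,6,10-trien-1-yl]naphthalene | COc1c(C)c(C/C=C(\C)CC/C=C(\C)CC/C=C(\C)CCC[C@@H]3CC[C@H]([C@H](C)CCCC(C)C)C3)c(OC)c2ccccc12 | intermediate
37 | 1,4-dimethoxy-2-methyl-3-[(3S,7S,11R)-3,7,11-trimethyl-14-[(1R,3S)-3-[(2R)-6-methylheptan-2-yl]cyclopentyl]tetradecyl]naphthalene | COc1c(C)c(CC[C@@H](C)CCC[C@@H](C)CCC[C@@H](C)CCC[C@@H]3CC[C@H]([C@H](C)CCCC(C)C)C3)c(OC)c2ccccc12 | intermediate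
38 | 2-methyl-3-[(3S,7S,11R)-3,7,11-trimethyl-14-[(1R,3S)-3-[(2R)-6-methylheptan-2-yl]cyclopentyl]tetradecyl]naphthalene-1,4-dione | CC1=C(CC[C@@H](C)CCC[C@@H](C)CCC[C@@H](C)CCC[C@@H]2CC[C@H]([C@H](C)CCCC(C)C)C2)C(=O)c2ccccc2C1=O | target

**Step count and risks**

Total step count: 23. Longest linear sequence: 18 steps (steps 1–14, then 20–23, from (R)-limonene); the naphthalene branch (steps 15–19) joins at step 20.

Steps most likely to fail:

Step 22. The catalyst may discriminate the faces of the C2'=C3' olefin, which sits next to the doubly ortho-substituted arene, less well than those of the two remote olefins, or double bonds may migrate before they are reduced. Either process leaves diastereomers that can no longer be separated at the end of the route. The fallback sets out from 31 and returns at 37, and fixes the stereotriad on the head fragment before the union. Alcohol 31 would be hydrogenated with the same class of Ir–N,P catalyst to (2R,6R,10S)-12-(1,4-dimethoxy-3-methylnaphthalen-2-yl)-2,6,10-trimethyldodecan-1-ol F1. At this stage the hydroxyl group allows the diastereomer content to be checked and upgraded (ester derivatives, chromatography). Iodination (I2, PPh3, imidazole) would give 2-[(3S,7R,11R)-12-iodo-3,7,11-trimethyldodecyl]-1,4-dimethoxy-3-methylnaphthalene F2. F2 would alkylate dianion 33 (THF/DMPU, −78 to −20 °C) to N'-[(4R,8R,12S)-14-(1,4-dimethoxy-3-methylnaphthalen-2-yl)-4,8,12-trimethyl-1-[(1R,3S)-3-[(2R)-6-methylheptan-2-yl]cyclopentyl]tetradecylidene]-4-methylbenzenesulfonohydrazide F3. Catecholborane/NaOAc reduction of F3 gives 37 directly, so steps 19 and 22 are no longer needed.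

Step 12. The cationic Rh catalyst may isomerise the secondary allylic alcohol to the saturated ketone faster than it hydrogenates it, which bypasses the hydroxyl-directed delivery, or the hydroxyl group may bind too weakly for complete face control. Both processes erode the cis relationship at C15'. The fallback sets out from 20 and returns at 22, and replaces the directing group by steric control on the enone. MnO2 (CH2Cl2, rt) would oxidise 20 to 1-[(4S)-4-[(2R,4Z)-6-methylhept-4-en-2-yl]cyclopent-1-en-1-yl]ethan-1-one F4. Heterogeneous hydrogenation (H2, Pd/C, EtOAc) would then saturate both olefins, hydrogen being taken up on the ring face opposite the C18' side chain, to give cis ketone 22. A minor trans ketone would be removed by chromatography at 22 or after conversion into 23.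

Step 18. Over-oxidation to the enal, competing oxidation at the two internal olefins or at the benzylic-allylic C1' position, and stalling at low conversion may all cut the supply of 31. The fallback sets out from 30 and returns at 31; it oxidises the terminal olefin selectively and rebuilds the E olefin. NBS in aqueous THF would convert 30 at the terminal olefin into (6E,10E)-3-bromo-12-(1,4-dimethoxy-3-methylnaphthalen-2-yl)-2,6,10-trimethyldodeca-6,10-dien-2-ol F5. K2CO3/MeOH would close it to 2-[(2E,6E)-9-(3,3-dimethyloxiran-2-yl)-3,7-dimethylnona-2,6-dien-1-yl]-1,4-dimethoxy-3-methylnaphthalene F6. Periodic acid would cleave the epoxide to (4E,8E)-10-(1,4-dimethoxy-3-methylnaphthalen-2-yl)-4,8-dimethyldeca-4,8-dienal F7. Wittig reaction with ethyl 2-(triphenylphosphoranylidene)propanoate would give ethyl (2E,6E,10E)-12-(1,4-dimethoxy-3-methylnaphthalen-2-yl)-2,6,10-trimethyldodeca-2,6,10-trienoate F8, and DIBAL-H reduction returns allylic alcohol 31.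

Further compounds
F1 | step 22 | (2R,6R,10S)-12-(1,4-dimethoxy-3-methylnaphthalen-2-yl)-2,6,10-trimethyldodecan-1-ol | COc1c(C)c(CC[C@@H](C)CCC[C@@H](C)CCC[C@@H](C)CO)c(OC)c2ccccc12
F2 | step 22 | 2-[(3S,7R,11R)-12-iodo-3,7,11-trimethyldodecyl]-1,4-dimethoxy-3-methylnaphthalene | COc1c(C)c(CC[C@@H](C)CCC[C@@H](C)CCC[C@@H](C)CI)c(OC)c2ccccc12
F3 | step 22 | N'-[(4R,8R,12S)-14-(1,4-dimethoxy-3-methylnaphthalen-2-yl)-4,8,12-trimethyl-1-[(1R,3S)-3-[(2R)-6-methylheptan-2-yl]cyclopentyl]tetradecylidene]-4-methylbenzenesulfonohydrazide | COc1c(C)c(CC[C@@H](C)CCC[C@@H](C)CCC[C@@H](C)CC/C(=N\NS(=O)(=O)c3ccc(C)cc3)[C@@H]3CC[C@H]([C@H](C)CCCC(C)C)C3)c(OC)c2ccccc12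
F4 | step 12 | 1-[(4S)-4-[(2R,4Z)-6-methylhept-4-en-2-yl]cyclopent-1-en-1-yl]ethan-1-one | CC(=O)C1=CC[C@H]([C@H](C)C/C=C\C(C)C)C1
F5 | step 18 | (6E,10E)-3-bromo-12-(1,4-dimethoxy-3-methylnaphthalen-2-yl)-2,6,10-trimethyldodeca-6,10-dien-2-ol | COc1c(C)c(C/C=C(\C)CC/C=C(\C)CCC(Br)C(C)(C)O)c(OC)c2ccccc12
F6 | step 18 | 2-[(2E,6E)-9-(3,3-dimethyloxiran-2-yl)-3,7-dimethylnona-2,6-dien-1-yl]-1,4-dimethoxy-3-methylnaphthalene | COc1c(C)c(C/C=C(\C)CC/C=C(\C)CCC3OC3(C)C)c(OC)c2ccccc12
F7 | step 18 | (4E,8E)-10-(1,4-dimethoxy-3-methylnaphthalen-2-yl)-4,8-dimethyldeca-4,8-dienal | COc1c(C)c(C/C=C(\C)CC/C=C(\C)CCC=O)c(OC)c2ccccc12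
F8 | step 18 | ethyl (2E,6E,10E)-12-(1,4-dimethoxy-3-methylnaphthalen-2-yl)-2,6,10-trimethyldodeca-2,6,10-trienoate | COc1c(C)c(C/C=C(\C)CC/C=C(\C)CC/C=C(\C)C(=O)OCC)c(OC)c2ccccc12
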